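**Two times.** Expect an intermediate molecule in this flask to last τ = 9.18 min, its mean life before becoming product, and hold that against the run of 12 min, which is longer. Their ratio is x = 1.31.

| flask | starting material | reagent | free catalyst | second catalyst | remark | time |
|---|---|---|---|---|---|---|
| theta | 24 mM | 72 mM | 43 µM | 32 µM (in portions, 2) | run made earlier; portions every 50 s |  |
| delta | 24 mM | 72 mM | 43 µM | 72 µM (in portions, 2) | run made earlier; portions every 50 s |  |
| epsilon | 24 mM | 140 mM | 43 µM | 48 µM (in portions, 2) | run made earlier; portions every 50 s |  |
| flask | 24 mM | 72.0 mM | 43 µM | 48 µM (in portions, 2) | the portions of second catalyst follow each other after 50 s, the first at the start | 12 min |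

- theta (time / min: product / %, intermediate / %): 1.00: 1.1, 5.1; 2.00: 0.5, 7.5; 4.00: 1.8, 13.5; 8.00: 6.4, 19.4; 15.0: 18.4, 24.6
- delta (time / min: product / %, intermediate / %): 1.33: 0.2, 5.4; 4.00: 4.3, 11.1; 6.00: 8.6, 13.6; 10.0: 18.0, 14.7; 15.0: 28.8, 14.8
- epsilon (time / min: product / %, intermediate / %): 1.00: 0.7, 2.7; 2.00: 1.9, 7.0; 4.00: 5.0, 9.8; 8.00: 15.0, 12.5; 15.0: 31.6, 9.9

(each reading ± 0.5 percentage points)

- concentration of product at 12 min, in mM
- concentration of intermediate at 12 min, in mM
- concentration of reagent at 12 min, in mM

- the earlier runs were read with a standard deviation of 0.5 percentage points

**Reading τ.** At 15.0 min, product plus intermediate reads 43.0% in theta, 43.6% in delta and 41.5% in epsilon, so you may take the feed of intermediate as common to these runs. The split between the two differs. Epsilon has this flask's second catalyst, and over its last interval product gained 17 points while intermediate averaged 11.2%. I assume the loss of intermediate is proportional to reagent, so I stretch epsilon's life by the ratio of reagent charges.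

**One molecule.** Take a molecule born at a random moment of the run, with births spread evenly. Its chance of being product at the end is 1 − (1 − e^−x)/x = 44.2%. Delta's readings, interpolated, put the converted part at 37.1%. My reckoning is therefore 3.93 mM of product and 4.96 mM of intermediate, with one reagent per product leaving 68.1 mM.

**The forecast.** It gives 4.1 mM, 4.7 mM and 67.9 mM, more product than my reckoning, holding that “the first step depends on neither reagent nor second catalyst”.

**The result.** The flask gives 4.28 mM, 4.65 mM and 67.7 mM.

    starting material + free catalyst → spent catalyst (k = 0.0170 /M/s)
    starting material + free catalyst → free catalyst + intermediate (k = 17.0 /M/s)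
    reagent + second catalyst + intermediate → second catalyst + product (k = 540 /M²/s)

**The neighbour.** A neighbour flask holds 0.012 mM of second catalyst, a quarter of this flask's charge. Taking the loss of intermediate as proportional to second catalyst, as the third equation has it, τ for the neighbour flask stretches to 36.7 min, and the same chance falls to 14.7%. The neighbour flask gives 1.47 mM of product, less than this flask's 4.28 mM, and 7.45 mM of intermediate, so product is 16.5% of the two.

The earlier runs and the new flask come from a simulation for substances that don't exist; noise was put on by code.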